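**Plan**
Cuts: (a) the six O–benzyl bonds of a fully protected precursor; (b) C2–C1' of the flavanone, the bond at the only stereocentre; (c) in one operation C4a''–C4'', C3''–C4'' and O1''–C2'' of the flavone pyranone (ring C''); (d) the C3'–C6'' biaryl bond.
Enabling feature: in flavone ring A'' the biaryl carbon C6'' stands para to C8a''–O1''. The ring A'' precursor is therefore a 4-aryl-3,5-bis(benzyloxy)phenol with a mirror plane through C1 and C4, so either ortho carbon can become C4a'' and a C8'' linkage cannot arise.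
Forward: the biaryl bond is made first on a small symmetric iodide, then ring C'' is closed from iodophenol, CO and arylacetylene. The aryl chloride is then turned into a boronic acid and joined to a chromone that already holds flavanone rings A and C (from phloroacetophenone), and global hydrogenolysis follows.
Stereochemistry: (2S) comes from a ligand-controlled palladium-catalysed 1,4-addition of the arylboronic acid to the chromone with (R)-t-BuPyOx. The last step is neutral, so the configuration is kept.
Locants: plain and single-primed for the flavanone half, double-primed for the flavone half.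

Key step: step 6

Assumption: the C3'–C6'' axis has three oxygen substituents and one hydrogen in its ortho positions and no axial descriptor in the target, so it is taken as freely rotating. Benzylated intermediates made after ring A'' loses its symmetry may show slowly exchanging rotamers, which does not affect the route.

Step 1
Reactants: 1 3,5-bis(benzyloxy)phenol
Product: 2 [3,5-bis(benzyloxy)phenoxy]triisopropylsilane
Conditions: TIPSCl, imidazole, DMF, rt
Reagents that add atoms: triisopropylsilyl chloride, CC(C)[Si](Cl)(C(C)C)C(C)C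
Why: Standard imidazole-mediated O-silylation of a phenol, with the triisopropylsilyl group chosen because its bulk screens both ring carbons next to its oxygen in step 2.

Step 2
Reactants: 2 [3,5-bis(benzyloxy)phenoxy]triisopropylsilane
Product: 3 [3,5-bis(benzyloxy)-4-iodophenoxy]triisopropylsilane
Conditions: NIS (1.0 equiv), CH2Cl2/MeCN, −20 °C to rt, dark
Reagents that add atoms: N-iodosuccinimide, O=C1CCC(=O)N1I
Why: Electrophilic aromatic iodination of a phloroglucinol triether: the three ring C–H positions are activated alike, so the silyl group should steer iodine to the carbon between the two benzyloxy groups, para to the silyloxy group, and iodine rather than bromine is installed so that step 3 can run on a catalyst that does not touch aryl chlorides.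

Step 3
Reactants: 3 [3,5-bis(benzyloxy)-4-iodophenoxy]triisopropylsilane; 4 2-benzyloxy-5-chlorophenylboronic acid
Product: 5 2,2',6-tris(benzyloxy)-5'-chloro-4-(triisopropylsilyloxy)biphenyl
Conditions: Pd(PPh3)4 (5 mol %), K3PO4, 1,4-dioxane/H2O, 90 °C
Reagents that add atoms: none
Why: Suzuki–Miyaura coupling in which triphenylphosphine-ligated zerovalent palladium inserts into the C–I bond of 3 but leaves the C–Cl bond of 4 and 5 alone, a type of union well known for 2,6-dialkoxyaryl iodides and ortho-alkoxyarylboron partners despite the three ortho substituents.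

Step 4
Reactants: 5 2,2',6-tris(benzyloxy)-5'-chloro-4-(triisopropylsilyloxy)biphenyl
Product: 6 3,5-bis(benzyloxy)-4-(2-benzyloxy-5-chlorophenyl)phenol
Conditions: TBAF, AcOH, THF, 0 °C
Reagents that add atoms: none
Why: Fluoride-driven cleavage of an aryl silyl ether (strong Si–F bond), buffered with acetic acid so that the electron-rich phenoxide is protonated at once, and harmless to benzyl ethers and the aryl chloride.

Step 5
Reactants: 6 3,5-bis(benzyloxy)-4-(2-benzyloxy-5-chlorophenyl)phenol
Product: 7 3,5-bis(benzyloxy)-4-(2-benzyloxy-5-chlorophenyl)-2-iodophenol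
Conditions: NIS (1.0 equiv), CH2Cl2, −20 to 0 °C, dark
Reagents that add atoms: N-iodosuccinimide, O=C1CCC(=O)N1I
Why: Electrophilic ortho-iodination of a free phenol: the para carbon is occupied by the aryl group and the two ortho carbons are mirror images of each other, so only one mono-iodide can arise, and one equivalent of reagent at low temperature should hold back the second iodination.

Step 6
Reactants: 7 3,5-bis(benzyloxy)-4-(2-benzyloxy-5-chlorophenyl)-2-iodophenol; 8 1-benzyloxy-4-ethynylbenzene; 9 carbon monoxide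
Product: 12 5,7-bis(benzyloxy)-6-(2-benzyloxy-5-chlorophenyl)-2-(4-benzyloxyphenyl)-4H-chromen-4-one, via ortho-hydroxyaryl ynone 10 (not isolated), via diethylamino enaminone 11 (not isolated)
Conditions: PdCl2(PPh3)2 (5 mol %), CO (20 bar), 8 (1.5 equiv), Et2NH, 120 °C, autoclave, no copper salt
Reagents that add atoms: carbon monoxide (reactant 9), [C-]#[O+]; diethylamine, CCNCC (its atoms stand only in intermediate 11 and leave again on ring closure)
Why: Zerovalent palladium, formed from PdCl2(PPh3)2 under CO and amine, inserts into the C–I bond of 7, CO inserts to give an aroylpalladium iodide, and the amine-deprotonated alkyne 8 is transferred and reductively eliminated as ynone 10, which creates C4a''–C4'' and C3''–C4''. Diethylamine then adds to the β-carbon of the ynone to give enaminone 11, and the neighbouring phenol oxygen attacks that same carbon and expels the amine, which creates O1''–C2'' and closes ring C'' by a 6-endo-trig addition–elimination. The closest known reaction type is the palladium-catalysed carbonylative coupling and cyclisation of 2-iodophenols with terminal arylacetylenes in secondary amines, an established flavone synthesis. No stereocentre is formed. Three selectivities are needed: C–I over C–Cl insertion, secured by the much weaker C–I bond and a triphenylphosphine catalyst that ignores electron-rich aryl chlorides; carbonylative over direct alkynylation (which would drain into benzofuran closure), secured by copper-free conditions, CO pressure and the fast CO insertion of an electron-rich arylpalladium; and flavone over aurone, secured because the enaminone offers the phenol only its β-carbon. The C6'' position of the biaryl bond needs no control here, since the only free hydroxyl of 7 sits para to the aryl group.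

Step 7
Reactants: 12 5,7-bis(benzyloxy)-6-(2-benzyloxy-5-chlorophenyl)-2-(4-benzyloxyphenyl)-4H-chromen-4-one
Product: 13 5,7-bis(benzyloxy)-6-[2-benzyloxy-5-(4,4,5,5-tetramethyl-1,3,2-dioxaborolan-2-yl)phenyl]-2-(4-benzyloxyphenyl)-4H-chromen-4-one
Conditions: B2pin2, Pd2(dba)3 (2 mol %), XPhos (8 mol %), KOAc, 1,4-dioxane, 100 °C
Reagents that add atoms: bis(pinacolato)diboron, CC1(C)OB(OC1(C)C)B1OC(C)(C)C(C)(C)O1
Why: Miyaura borylation of an aryl chloride, made possible by the bulky electron-rich ligand XPhos, at a C–Cl bond with two free ortho positions, while KOAc is too weak a base to start Suzuki homocoupling or to open the pyranone.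

Step 8
Reactants: 13 the pinacol boronate of step 7
Product: 14 {4-benzyloxy-3-[5,7-bis(benzyloxy)-2-(4-benzyloxyphenyl)-4-oxo-4H-chromen-6-yl]phenyl}boronic acid
Conditions: NaIO4, NH4OAc, acetone/THF/H2O, rt
Reagents that add atoms: water, O
Why: Oxidative hydrolysis of a pinacol boronate: periodate cleaves the pinacol released in the hydrolysis equilibrium (glycol cleavage) and so drives it to the free boronic acid, which transmetalates readily in step 11.

Step 9
Reactants: 15 2,4,6-trihydroxyacetophenone
Product: 16 1-[2,4-bis(benzyloxy)-6-hydroxyphenyl]ethan-1-one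
Conditions: BnBr (2.05 equiv), K2CO3, DMF, rt to 60 °C
Reagents that add atoms: benzyl bromide, BrCc1ccccc1
Why: Williamson etherification in which the hydroxyl group hydrogen-bonded to the acetyl carbonyl is the least nucleophilic and stays free when two equivalents of benzyl bromide are used.

Step 10
Reactants: 16 1-[2,4-bis(benzyloxy)-6-hydroxyphenyl]ethan-1-one
Product: 18 5,7-bis(benzyloxy)-4H-chromen-4-one, via dimethylamino enaminone 17 (not isolated)
Conditions: Me2NCH(OMe)2, toluene, 100 °C; then conc. HCl, CH2Cl2, rt to 40 °C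
Reagents that add atoms: N,N-dimethylformamide dimethyl acetal, COC(OC)N(C)C
Why: Condensation of the acetyl CH3 with the amide acetal gives enaminone 17, and acid then triggers attack of the ortho phenol on the β-carbon with loss of dimethylamine, the standard enaminone route from 2-hydroxyacetophenones to 2,3-unsubstituted chromones.

Step 11
Reactants: 14 the arylboronic acid of step 8; 18 5,7-bis(benzyloxy)-4H-chromen-4-one
Product: 19 (2S)-5,7-bis(benzyloxy)-2-{4-benzyloxy-3-[5,7-bis(benzyloxy)-2-(4-benzyloxyphenyl)-4-oxo-4H-chromen-6-yl]phenyl}-2,3-dihydro-4H-chromen-4-one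
Conditions: Pd(OCOCF3)2 (10 mol %), (R)-t-BuPyOx [(4R)-4-tert-butyl-2-(pyridin-2-yl)-4,5-dihydro-1,3-oxazole, 12 mol %], NH4PF6 (30 mol %), H2O (5 equiv), 18 (2 equiv), ClCH2CH2Cl, 60 °C
Reagents that add atoms: none
Why: Enantioselective palladium-catalysed conjugate addition of an arylboronic acid to a chromone: the aryl group of 14 passes to a cationic divalent palladium–PyOx complex, adds across C2=C3 of 18 in the enantiodetermining carbopalladation and the palladium enolate is protonated by water, the tert-butyl group of the (R)-ligand leaving open the face that gives (2S), a sense taken from the known pairing of the (S)-ligand with (R)-configured adducts of cyclic enones (same spatial arrangement, same descriptor for a flavanone), while the nearly neutral medium prevents retro-oxa-Michael racemisation and the 2-aryl-substituted pyranone inside 14 is too hindered to compete as acceptor.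

Step 12
Reactants: 19 the hexabenzyl ether of step 11
Product: 20 (2S)-2-{3-[5,7-dihydroxy-2-(4-hydroxyphenyl)-4-oxo-4H-chromen-6-yl]-4-hydroxyphenyl}-5,7-dihydroxy-2,3-dihydro-4H-chromen-4-one (CNP0277421.1)
Conditions: H2 (1 atm), Pd/C (10 wt %), THF/MeOH, rt
Reagents that add atoms: none
Why: Catalytic hydrogenolysis of six aryl benzyl ethers, which are cleaved far faster than the flavone C2''=C3'' bond is saturated or the cyclic C2–O1 bond is broken, and the neutral medium avoids the ring-opening path by which 4'-hydroxyflavanones racemise.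

**Compound list**
1 | 3,5-bis(benzyloxy)phenol | Oc1cc(OCc2ccccc2)cc(OCc2ccccc2)c1 | starting material
2 | [3,5-bis(benzyloxy)phenoxy]triisopropylsilane | CC(C)[Si](Oc1cc(OCc2ccccc2)cc(OCc2ccccc2)c1)(C(C)C)C(C)C | intermediate
3 | [3,5-bis(benzyloxy)-4-iodophenoxy]triisopropylsilane | CC(C)[Si](Oc1cc(OCc2ccccc2)c(I)c(OCc2ccccc2)c1)(C(C)C)C(C)C | intermediate
4 | 2-benzyloxy-5-chlorophenylboronic acid | OB(O)c1cc(Cl)ccc1OCc1ccccc1 | starting material
5 | 2,2',6-tris(benzyloxy)-5'-chloro-4-(triisopropylsilyloxy)biphenyl | CC(C)[Si](Oc1cc(OCc2ccccc2)c(-c2cc(Cl)ccc2OCc2ccccc2)c(OCc2ccccc2)c1)(C(C)C)C(C)C | intermediate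
6 | 3,5-bis(benzyloxy)-4-(2-benzyloxy-5-chlorophenyl)phenol | Oc1cc(OCc2ccccc2)c(-c2cc(Cl)ccc2OCc2ccccc2)c(OCc2ccccc2)c1 | intermediate
7 | 3,5-bis(benzyloxy)-4-(2-benzyloxy-5-chlorophenyl)-2-iodophenol | Oc1cc(OCc2ccccc2)c(-c2cc(Cl)ccc2OCc2ccccc2)c(OCc2ccccc2)c1I | intermediate
8 | 1-benzyloxy-4-ethynylbenzene | C#Cc1ccc(OCc2ccccc2)cc1 | starting material
9 | carbon monoxide | [C-]#[O+] | starting material
10 | 1-[4,6-bis(benzyloxy)-5-(2-benzyloxy-5-chlorophenyl)-2-hydroxyphenyl]-3-(4-benzyloxyphenyl)prop-2-yn-1-one (not isolated) | O=C(C#Cc1ccc(OCc2ccccc2)cc1)c1c(O)cc(OCc2ccccc2)c(-c2cc(Cl)ccc2OCc2ccccc2)c1OCc1ccccc1 | intermediate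
11 | 1-[4,6-bis(benzyloxy)-5-(2-benzyloxy-5-chlorophenyl)-2-hydroxyphenyl]-3-(4-benzyloxyphenyl)-3-(diethylamino)prop-2-en-1-one (not isolated, double-bond geometry not fixed) | O=C(C=C(N(CC)CC)c1ccc(OCc2ccccc2)cc1)c1c(O)cc(OCc2ccccc2)c(-c2cc(Cl)ccc2OCc2ccccc2)c1OCc1ccccc1 | intermediate
12 | 5,7-bis(benzyloxy)-6-(2-benzyloxy-5-chlorophenyl)-2-(4-benzyloxyphenyl)-4H-chromen-4-one | O=c1cc(-c2ccc(OCc3ccccc3)cc2)oc2cc(OCc3ccccc3)c(-c3cc(Cl)ccc3OCc3ccccc3)c(OCc3ccccc3)c12 | intermediate
13 | 5,7-bis(benzyloxy)-6-[2-benzyloxy-5-(4,4,5,5-tetramethyl-1,3,2-dioxaborolan-2-yl)phenyl]-2-(4-benzyloxyphenyl)-4H-chromen-4-one | O=c1cc(-c2ccc(OCc3ccccc3)cc2)oc2cc(OCc3ccccc3)c(-c3cc(B4OC(C)(C)C(C)(C)O4)ccc3OCc3ccccc3)c(OCc3ccccc3)c12 | intermediate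
14 | {4-benzyloxy-3-[5,7-bis(benzyloxy)-2-(4-benzyloxyphenyl)-4-oxo-4H-chromen-6-yl]phenyl}boronic acid | O=c1cc(-c2ccc(OCc3ccccc3)cc2)oc2cc(OCc3ccccc3)c(-c3cc(B(O)O)ccc3OCc3ccccc3)c(OCc3ccccc3)c12 | intermediate
15 | 2,4,6-trihydroxyacetophenone | CC(=O)c1c(O)cc(O)cc1O | starting material
16 | 1-[2,4-bis(benzyloxy)-6-hydroxyphenyl]ethan-1-one | CC(=O)c1c(O)cc(OCc2ccccc2)cc1OCc1ccccc1 | intermediate
17 | (E)-1-[2,4-bis(benzyloxy)-6-hydroxyphenyl]-3-(dimethylamino)prop-2-en-1-one (not isolated) | CN(C)/C=C/C(=O)c1c(O)cc(OCc2ccccc2)cc1OCc1ccccc1 | intermediate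
18 | 5,7-bis(benzyloxy)-4H-chromen-4-one | O=c1ccoc2cc(OCc3ccccc3)cc(OCc3ccccc3)c12 | intermediate
19 | (2S)-5,7-bis(benzyloxy)-2-{4-benzyloxy-3-[5,7-bis(benzyloxy)-2-(4-benzyloxyphenyl)-4-oxo-4H-chromen-6-yl]phenyl}-2,3-dihydro-4H-chromen-4-one | O=C1C[C@@H](c2ccc(OCc3ccccc3)c(-c3c(OCc4ccccc4)cc4oc(-c5ccc(OCc6ccccc6)cc5)cc(=O)c4c3OCc3ccccc3)c2)Oc2cc(OCc3ccccc3)cc(OCc3ccccc3)c21 | intermediate
20 | (2S)-2-{3-[5,7-dihydroxy-2-(4-hydroxyphenyl)-4-oxo-4H-chromen-6-yl]-4-hydroxyphenyl}-5,7-dihydroxy-2,3-dihydro-4H-chromen-4-one | O=C1C[C@@H](c2ccc(O)c(-c3c(O)cc4oc(-c5ccc(O)cc5)cc(=O)c4c3O)c2)Oc2cc(O)cc(O)c21 | target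

**Count and risks**
Total step count: 12.
Longest linear sequence: 10 (steps 1–8, 11, 12). Steps 9 and 10 form the side branch.

**Risk 1, step 11.**
- The chromone receives electron density from two alkoxy groups and may accept the arylpalladium only slowly, so protodeboronation of the valuable boronic acid could outrun the addition.
- Facial discrimination could erode with so large an aryl group, or run opposite to the analogy used.
- The sense of induction would first be checked with 4-benzyloxyphenylboronic acid and 18, whose adduct leads to naringenin of known sign of rotation. The antipodal ligand is at hand if the sense is reversed.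
- The fallback sets out from 12 and comes back at 19. It closes flavanone ring C from a chalcone and separates the enantiomers by catalytic kinetic resolution.
- Chloride 12 is vinylated with potassium vinyltrifluoroborate (Pd(OAc)2, RuPhos, Cs2CO3, THF/H2O, 85 °C) to the styrene F1. Lemieux–Johnson cleavage (OsO4 cat., NaIO4, 2,6-lutidine, dioxane/H2O) then attacks the terminal alkene ahead of the pyranone double bond and gives the aldehyde F2.
- Claisen–Schmidt condensation of F2 with acetophenone 16 (KOH, EtOH/THF, rt) gives the 2'-hydroxychalcone F3. NaOAc in refluxing EtOH closes it by oxa-Michael addition to the racemic flavanone F4.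
- Asymmetric transfer hydrogenation with RuCl[(R,R)-TsDPEN](p-cymene) and HCO2H/Et3N, stopped near half conversion, should reduce the (2R)-enantiomer to the cis-(2R,4R)-flavan-4-ol F5. The (2S)-ketone 19 is left behind and separated by chromatography.

**Risk 2, step 6.**
- Insertion of palladium into a C–I bond flanked by a phenoxide and a benzyloxy group on a very electron-rich ring may be slow.
- The crowded aroylpalladium may be captured by diethylamine (aminocarbonylation) faster than by the alkyne.
- Alkynylation without CO uptake, followed by five-membered ring closure, may drain material.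
- The fallback sets out from 7 and 8, re-enters at ynone 10 and so comes back at 12. It makes the ynone by polar acylation, so C4'' comes from a carbamoyl chloride instead of CO.
- Phenol 7 is protected (MOMCl, iPr2NEt, CH2Cl2) as the methoxymethyl ether F6. Alkyne 8 is lithiated (n-BuLi, THF, −78 °C) and acylated with N-methoxy-N-methylcarbamoyl chloride to the Weinreb propiolamide F7.
- Iodine–lithium exchange on F6 (n-BuLi, THF, −78 °C) followed by addition of F7 gives the protected ynone F8.
- Aqueous HCl in THF/iPrOH removes the acetal to release 10, and Et2NH in DMF at rt to 60 °C closes it through 11 to 12.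

**Risk 3, step 2.**
- Iodination may spread over the ortho and para sites if the silyl group shields less than expected. Statistics and the para-benzyloxy activation both favour the carbons next to the silyloxy group, and the isomers may be hard to separate.
- The fallback sets out from 1 and comes back at 5. It fixes the position by oxidation instead of by substitution.
- Phenol 1 is oxidised with (KSO3)2NO (Teuber reaction, KH2PO4 buffer, acetone/H2O), which places oxygen on the free para carbon and gives 2,6-bis(benzyloxy)-1,4-benzoquinone F9. Na2S2O4 (THF/H2O) reduces it to the hydroquinone F10.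
- TIPSCl and imidazole silylate the open hydroxyl rather than the one flanked by two benzyloxy groups, giving the monosilyl ether F11. Tf2O and pyridine then give the aryl triflate F12.
- Suzuki–Miyaura coupling of F12 with 4 (Pd(PPh3)4, K3PO4, KBr, dioxane, 100 °C), in which triflate reacts ahead of chloride, gives 5.

**Further compounds**
F1 | step 11 | 5,7-bis(benzyloxy)-6-(2-benzyloxy-5-ethenylphenyl)-2-(4-benzyloxyphenyl)-4H-chromen-4-one | O=c1cc(-c2ccc(OCc3ccccc3)cc2)oc2cc(OCc3ccccc3)c(-c3cc(C=C)ccc3OCc3ccccc3)c(OCc3ccccc3)c12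
F2 | step 11 | 4-benzyloxy-3-[5,7-bis(benzyloxy)-2-(4-benzyloxyphenyl)-4-oxo-4H-chromen-6-yl]benzaldehyde | O=c1cc(-c2ccc(OCc3ccccc3)cc2)oc2cc(OCc3ccccc3)c(-c3cc(C=O)ccc3OCc3ccccc3)c(OCc3ccccc3)c12
F3 | step 11 | (E)-1-[2,4-bis(benzyloxy)-6-hydroxyphenyl]-3-{4-benzyloxy-3-[5,7-bis(benzyloxy)-2-(4-benzyloxyphenyl)-4-oxo-4H-chromen-6-yl]phenyl}prop-2-en-1-one | O=C(/C=C/c1ccc(OCc2ccccc2)c(-c2c(OCc3ccccc3)cc3oc(-c4ccc(OCc5ccccc5)cc4)cc(=O)c3c2OCc2ccccc2)c1)c1c(O)cc(OCc2ccccc2)cc1OCc1ccccc1
F4 | step 11 | racemic 5,7-bis(benzyloxy)-2-{4-benzyloxy-3-[5,7-bis(benzyloxy)-2-(4-benzyloxyphenyl)-4-oxo-4H-chromen-6-yl]phenyl}-2,3-dihydro-4H-chromen-4-one | O=C1CC(c2ccc(OCc3ccccc3)c(-c3c(OCc4ccccc4)cc4oc(-c5ccc(OCc6ccccc6)cc5)cc(=O)c4c3OCc3ccccc3)c2)Oc2cc(OCc3ccccc3)cc(OCc3ccccc3)c21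
F5 | step 11 | 5,7-bis(benzyloxy)-6-{2-benzyloxy-5-[(2R,4R)-5,7-bis(benzyloxy)-4-hydroxy-3,4-dihydro-2H-chromen-2-yl]phenyl}-2-(4-benzyloxyphenyl)-4H-chromen-4-one | O[C@@H]1C[C@H](c2ccc(OCc3ccccc3)c(-c3c(OCc4ccccc4)cc4oc(-c5ccc(OCc6ccccc6)cc5)cc(=O)c4c3OCc3ccccc3)c2)Oc2cc(OCc3ccccc3)cc(OCc3ccccc3)c21
F6 | step 6 | 1,3-bis(benzyloxy)-2-(2-benzyloxy-5-chlorophenyl)-4-iodo-5-(methoxymethoxy)benzene | COCOc1cc(OCc2ccccc2)c(-c2cc(Cl)ccc2OCc2ccccc2)c(OCc2ccccc2)c1I
F7 | step 6 | 3-(4-benzyloxyphenyl)-N-methoxy-N-methylprop-2-ynamide | CON(C)C(=O)C#Cc1ccc(OCc2ccccc2)cc1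
F8 | step 6 | 1-[2,4-bis(benzyloxy)-3-(2-benzyloxy-5-chlorophenyl)-6-(methoxymethoxy)phenyl]-3-(4-benzyloxyphenyl)prop-2-yn-1-one | COCOc1cc(OCc2ccccc2)c(-c2cc(Cl)ccc2OCc2ccccc2)c(OCc2ccccc2)c1C(=O)C#Cc1ccc(OCc2ccccc2)cc1
F9 | step 2 | 2,6-bis(benzyloxy)cyclohexa-2,5-diene-1,4-dione | O=C1C=C(OCc2ccccc2)C(=O)C(OCc2ccccc2)=C1
F10 | step 2 | 2,6-bis(benzyloxy)benzene-1,4-diol | Oc1cc(OCc2ccccc2)c(O)c(OCc2ccccc2)c1
F11 | step 2 | 2,6-bis(benzyloxy)-4-(triisopropylsilyloxy)phenol | CC(C)[Si](Oc1cc(OCc2ccccc2)c(O)c(OCc2ccccc2)c1)(C(C)C)C(C)C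
F12 | step 2 | 2,6-bis(benzyloxy)-4-(triisopropylsilyloxy)phenyl trifluoromethanesulfonate | CC(C)[Si](Oc1cc(OCc2ccccc2)c(OS(=O)(=O)C(F)(F)F)c(OCc2ccccc2)c1)(C(C)C)C(C)C
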